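The route rests on cutting the diaryl ether between the bridging oxygen and C1′ of ring B. Ring B carries O-aryl at C1′, OH at C3′ and CH3 at C5′, the atom pattern of 5-methylcyclohexane-1,3-dione, so it enters dearomatised as racemic 3-chloro-5-methylcyclohex-2-enone. In one operation the O-2 phenoxide of ring A, a 3-O-benzyl-5-methoxysalicylate with O-2 flanked by CO2Me and OBn, displaces chloride by addition–elimination. This forges the congested C–O bond and differentiates the two orcinol oxygens without protecting ring B. Bromination–dehydrobromination then unveils the phenol, and debenzylation, ester reduction and lipase palmitoylation finish.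

Key step: step 5

Remark: the target SMILES holds no stereocentre, axis or stereogenic double bond, so the compound is achiral and there is no enantiomer to select. The only stereocentre on the route (C5 of the cyclohexenone) is carried as the racemate and disappears on aromatisation.

Step 1
Reactants: 1 methyl 2-hydroxy-5-methoxybenzoate (methyl 5-methoxysalicylate)
Product: 2 methyl 3-formyl-2-hydroxy-5-methoxybenzoate
Conditions: hexamethylenetetramine (2 equiv), TFA, 80 °C; then 2 M HCl, rt
Reagents that add atoms: hexamethylenetetramine, C1N2CN3CN1CN(C2)C3 (formyl carbon); water, O (formyl oxygen)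
Why: Duff formylation: the iminium electrophile from protonated hexamethylenetetramine should attack C3, the only open site ortho or para to the phenolic OH (C1 holds the ester, C5 the methoxy group), and hydride transfer within the aminal followed by acid hydrolysis of the resulting imine releases the aldehyde.

Step 2
Reactants: 2 methyl 3-formyl-2-hydroxy-5-methoxybenzoate
Product: 4 methyl 2,3-dihydroxy-5-methoxybenzoate, via aryl formate 3 (not isolated)
Conditions: 30% aq H2O2 (1.1 equiv), 1 M NaOH (1.05 equiv), THF–H2O, 0 °C, Ar; then 1 M HCl
Reagents that add atoms: hydrogen peroxide, OO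
Why: Dakin oxidation: hydroperoxide adds to the formyl group, the electron-rich aryl carbon migrates to oxygen to give formate 3, and this is hydrolysed at once, while a single equivalent of base at 0 °C under argon should spare the methyl ester and the air-sensitive catechol.

Step 3
Reactants: 4 methyl 2,3-dihydroxy-5-methoxybenzoate
Product: 5 methyl 3-(benzyloxy)-2-hydroxy-5-methoxybenzoate
Conditions: NaH (2.05 equiv), DMSO–THF, rt, Ar; BnBr (1.0 equiv), rt; then 1 M HCl
Reagents that add atoms: benzyl bromide, BrCc1ccccc1
Why: Williamson etherification of the catecholate dianion: the O-3 oxyanion is neither conjugated with the ester nor wedged between two substituents and is therefore the more nucleophilic one, and the chelated salicylate monoanion left after the first alkylation should not compete for the single equivalent of benzyl bromide.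

Step 4
Reactants: 6 5-methylcyclohexane-1,3-dione
Product: 7 3-chloro-5-methylcyclohex-2-en-1-one (racemic)
Conditions: (COCl)2 (1.2 equiv), DMF (cat.), CH2Cl2, 0 °C → rt
Reagents that add atoms: oxalyl chloride, O=C(Cl)C(=O)Cl
Why: Vilsmeier-type activation of the enol oxygen of the vinylogous acid followed by chloride addition–elimination gives the vinylogous acid chloride, and since the two carbonyl groups of 6 are enantiotopic only one constitution can form, as the racemate.

Step 5
Reactants: 5 methyl 3-(benzyloxy)-2-hydroxy-5-methoxybenzoate; 7 3-chloro-5-methylcyclohex-2-en-1-one (racemic, 1.3 equiv)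
Product: 8 methyl 3-(benzyloxy)-5-methoxy-2-[(5-methyl-3-oxocyclohex-1-en-1-yl)oxy]benzoate (racemic)
Conditions: Cs2CO3 (1.3 equiv), DMF, 4 Å MS, rt → 45 °C, Ar
Reagents that add atoms: none
Why: Cs2CO3 converts 5 into its caesium phenoxide, whose O-2 adds to the β-carbon C3 of 7 to give a chloro-substituted enolate that expels chloride and restores the enone (addition–elimination, vinylic nucleophilic substitution). The closest known reaction type is the etherification of phenols with 3-chlorocyclohex-2-enones to 3-aryloxycyclohexenones. Only the O-2–C3 bond forms; no ring is closed and no stereocentre is created, the C5 centre of 7 being carried as the racemate until aromatisation removes it. The step needs O- rather than C-attack, reaction at the right catechol oxygen and a single substitution: both ortho positions and the para position of the phenoxide are occupied so C-attack cannot rearomatise, the benzyl group leaves O-2 as the only free oxygen, and 7 offers one C–Cl carbon. A carbonyl-activated sp2 carbon approached from above the ring plane should tolerate the two ortho substituents better than a metal-catalysed arylation, and mild base, sieves and at most 45 °C should limit hydrolysis or self-condensation of 7 and Claisen-type attack of the enone α-carbon on the neighbouring ester.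

Step 6
Reactants: 8 methyl 3-(benzyloxy)-5-methoxy-2-[(5-methyl-3-oxocyclohex-1-en-1-yl)oxy]benzoate (racemic)
Product: 10 methyl 3-(benzyloxy)-2-(3-hydroxy-5-methylphenoxy)-5-methoxybenzoate, via 2-bromoenone 9 (not isolated)
Conditions: NBS (1.0 equiv), CH2Cl2, 0 °C, dark; water wash, solvent swap; DBU (2.5 equiv), PhMe, 80 °C, Ar; then 1 M HCl
Reagents that add atoms: N-bromosuccinimide, O=C1CCC(=O)N1Br (its bromine is held only in 9 and leaves again)
Why: α-Bromination of the push–pull enone at C2 followed by DBU-induced dehydrobromination (deconjugation to the β,γ-enone, then 1,4-loss of HBr using the C5–H) gives a cyclohexadienone that tautomerises to the phenol, a halogenation–elimination aromatisation known for 3-aryloxycyclohexenones that works without acid and water, so the hydrolysis-prone vinylogous aryl ester should survive, and that erases the C5 stereocentre.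

Step 7
Reactants: 10 methyl 3-(benzyloxy)-2-(3-hydroxy-5-methylphenoxy)-5-methoxybenzoate
Product: 11 methyl 3-hydroxy-2-(3-hydroxy-5-methylphenoxy)-5-methoxybenzoate
Conditions: H2 (1 atm), 10% Pd/C, EtOAc, rt
Reagents that add atoms: none
Why: Catalytic hydrogenolysis of the aryl benzyl ether, which leaves the diaryl ether, the aryl methyl ether and the ester untouched and is placed ahead of the ester reduction so that ring A has no benzylic C–O bond of its own while Pd and H2 are present.

Step 8
Reactants: 11 methyl 3-hydroxy-2-(3-hydroxy-5-methylphenoxy)-5-methoxybenzoate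
Product: 12 3-(hydroxymethyl)-2-(3-hydroxy-5-methylphenoxy)-5-methoxyphenol
Conditions: LiAlH4 (4 equiv), THF, 0 → 40 °C; then cold 1 M HCl
Reagents that add atoms: none
Why: Hydride reduction of the benzoate with excess LiAlH4, the two phenols being carried as aluminium phenoxides; the ring-A phenoxide is meta to the new CH2O group, so no quinone methide can form and over-reduction to the methyl compound should not occur.

Step 9
Reactants: 12 3-(hydroxymethyl)-2-(3-hydroxy-5-methylphenoxy)-5-methoxyphenol; 13 vinyl palmitate (vinyl hexadecanoate, 2 equiv)
Product: 14 Betaethrin H, [3-hydroxy-2-(3-hydroxy-5-methylphenoxy)-5-methoxyphenyl]methyl hexadecanoate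
Conditions: Novozym 435 (immobilised Candida antarctica lipase B), 2-methyl-2-butanol, 4 Å MS, 45 °C
Reagents that add atoms: none
Why: Lipase-catalysed irreversible transesterification: the palmitoyl-enzyme formed from the vinyl ester should be intercepted only by the primary benzylic alcohol, because phenols are very poor acyl acceptors for this serine hydrolase, and tautomerisation of the released vinyl alcohol to acetaldehyde blocks the back reaction.

Compound list
1 | methyl 2-hydroxy-5-methoxybenzoate | COC(=O)c1cc(OC)ccc1O | starting material
2 | methyl 3-formyl-2-hydroxy-5-methoxybenzoate | COC(=O)c1cc(OC)cc(C=O)c1O | intermediate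
3 | methyl 3-(formyloxy)-2-hydroxy-5-methoxybenzoate (not isolated) | COC(=O)c1cc(OC)cc(OC=O)c1O | intermediate
4 | methyl 2,3-dihydroxy-5-methoxybenzoate | COC(=O)c1cc(OC)cc(O)c1O | intermediate
5 | methyl 3-(benzyloxy)-2-hydroxy-5-methoxybenzoate | COC(=O)c1cc(OC)cc(OCc2ccccc2)c1O | intermediate
6 | 5-methylcyclohexane-1,3-dione | CC1CC(=O)CC(=O)C1 | starting material
7 | 3-chloro-5-methylcyclohex-2-en-1-one (racemic) | CC1CC(Cl)=CC(=O)C1 | intermediate
8 | methyl 3-(benzyloxy)-5-methoxy-2-[(5-methyl-3-oxocyclohex-1-en-1-yl)oxy]benzoate (racemic) | COC(=O)c1cc(OC)cc(OCc2ccccc2)c1OC1=CC(=O)CC(C)C1 | intermediate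
9 | methyl 3-(benzyloxy)-2-[(2-bromo-5-methyl-3-oxocyclohex-1-en-1-yl)oxy]-5-methoxybenzoate (racemic, not isolated) | COC(=O)c1cc(OC)cc(OCc2ccccc2)c1OC1=C(Br)C(=O)CC(C)C1 | intermediate
10 | methyl 3-(benzyloxy)-2-(3-hydroxy-5-methylphenoxy)-5-methoxybenzoate | COC(=O)c1cc(OC)cc(OCc2ccccc2)c1Oc1cc(C)cc(O)c1 | intermediate
11 | methyl 3-hydroxy-2-(3-hydroxy-5-methylphenoxy)-5-methoxybenzoate | COC(=O)c1cc(OC)cc(O)c1Oc1cc(C)cc(O)c1 | intermediate
12 | 3-(hydroxymethyl)-2-(3-hydroxy-5-methylphenoxy)-5-methoxyphenol | OCc1cc(OC)cc(O)c1Oc1cc(C)cc(O)c1 | intermediate
13 | vinyl palmitate | CCCCCCCCCCCCCCCC(=O)OC=C | starting material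
14 | Betaethrin H (achiral) | CCCCCCCCCCCCCCCC(=O)OCc1cc(OC)cc(O)c1Oc1cc(C)cc(O)c1 | target

Total step count: 9.
Longest linear sequence: 8 steps (1 → 2 → 4 → 5 → 8 → 10 → 11 → 12 → 14); step 4 is the side branch.

Steps most likely to fail

Step 6. Electrophilic bromination could stray onto the dialkoxy-substituted ring A or the benzylic CH2. The base could also trigger loss of the aryloxide or a Favorskii-type contraction instead of the 1,4-elimination. The fallback sets out from 8 and replaces halogenation by enolate chemistry at the other α-carbon. Kinetic deprotonation at C6 with LiHMDS in THF at −78 °C and trapping with TMSCl should give the cross-conjugated silyl dienol ether methyl 3-(benzyloxy)-5-methoxy-2-{[5-methyl-3-(trimethylsilyloxy)cyclohexa-1,3-dien-1-yl]oxy}benzoate F1. Saegusa–Ito oxidation of F1 with Pd(OAc)2 in MeCN at rt (palladium enolate at C6, β-hydride loss from C5) gives the 2,5-dienone, which tautomerises, and the route is rejoined at 10.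

Step 5. The substitution may be slow because the phenoxide is flanked by two ortho groups and is deactivated by the ester. Base-mediated hydrolysis or self-condensation of the chloroenone, or closure of the enone α-carbon onto the neighbouring methyl ester, could then take over. The fallback sets out from 5 and brings ring B in already aromatic. Commercial 3-bromo-5-methylphenol is benzylated (BnBr, K2CO3, acetone) to 1-(benzyloxy)-3-bromo-5-methylbenzene F2. This is converted by bromine–lithium exchange and borylation (n-BuLi, B(OiPr)3, THF, −78 °C; aq HCl) into [3-(benzyloxy)-5-methylphenyl]boronic acid F3. Chan–Lam coupling of F3 with 5 (Cu(OAc)2, pyridine, 4 Å MS, CH2Cl2, air, rt) should give methyl 3-(benzyloxy)-2-[3-(benzyloxy)-5-methylphenoxy]-5-methoxybenzoate F4. Hydrogenolysis of both benzyl ethers (H2, Pd/C, EtOAc) brings the material back to the route at 11.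

Step 9. The enzyme may turn the alcohol over only slowly because the CH2OH group sits next to the bulky aryloxy substituent, so conversion may stall. The fallback sets out from 12 and swaps kinetic selection in the acylation for selection in a deacylation. Exhaustive acylation with palmitoyl chloride (Et3N, DMAP, CH2Cl2) gives the tris-palmitate [3-(hexadecanoyloxy)-2-[3-(hexadecanoyloxy)-5-methylphenoxy]-5-methoxyphenyl]methyl hexadecanoate F5. Its two aryl esters, far more reactive toward amines than the alkyl ester, are then cleaved by aminolysis with pyrrolidine (2.2 equiv, THF, 0 °C), which returns to the route at 14.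

Further compounds
F1 | step 6 | methyl 3-(benzyloxy)-5-methoxy-2-{[5-methyl-3-(trimethylsilyloxy)cyclohexa-1,3-dien-1-yl]oxy}benzoate (racemic) | COC(=O)c1cc(OC)cc(OCc2ccccc2)c1OC1=CC(O[Si](C)(C)C)=CC(C)C1
F2 | step 5 | 1-(benzyloxy)-3-bromo-5-methylbenzene | Cc1cc(Br)cc(OCc2ccccc2)c1
F3 | step 5 | [3-(benzyloxy)-5-methylphenyl]boronic acid | Cc1cc(OCc2ccccc2)cc(B(O)O)c1
F4 | step 5 | methyl 3-(benzyloxy)-2-[3-(benzyloxy)-5-methylphenoxy]-5-methoxybenzoate | COC(=O)c1cc(OC)cc(OCc2ccccc2)c1Oc1cc(C)cc(OCc2ccccc2)c1
F5 | step 9 | [3-(hexadecanoyloxy)-2-[3-(hexadecanoyloxy)-5-methylphenoxy]-5-methoxyphenyl]methyl hexadecanoate | CCCCCCCCCCCCCCCC(=O)OCc1cc(OC)cc(OC(=O)CCCCCCCCCCCCCCC)c1Oc1cc(C)cc(OC(=O)CCCCCCCCCCCCCCC)c1
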